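**Strategy.** The decalin is cut at C5–C10 and C8–C9, the two ring bonds that flank the C9–C10 bond linking the oxygenated, fully substituted C9 to quaternary C10. One intramolecular Diels–Alder reaction therefore suffices: a (Z)-2-benzyloxy-3-methyl enoate (C9=C10, ester carbon C11) adds across an (E,E)-diene (C5–C8) through the C1–C4 tether, closing rings A and B and setting C5, C8, C9 and C10. The precursor is an acyclic triene ester that already holds C3 and C4; its dienophile geometry is fixed by chelation-controlled enol triflation and methyl cross-coupling. Afterwards C8 is corrected by alkene transposition and radical hydrogenation, and the spiro ether-lactone is built through a Sharpless epoxide.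

Key step: step 15

Atom labels follow labdane numbering (C1–C20); TBS = tert-butyldimethylsilyl, Bn = benzyl; "pentanorlabdane" means the C15 core lacking C12–C16.
Remark: the facial sense of the phosphoric acid (step 6) and of the tartrate (step 26) is taken from the accepted models of these reactions; should either run the other way on this substrate, the enantiomeric catalyst or ligand is used.

## Route

Step 1
Reactants: 1 tert-butyldimethyl(prop-2-yn-1-yloxy)silane
Product: 2 methyl 4-(TBS-oxy)but-2-ynoate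
Conditions: n-BuLi, THF, −78 °C; ClCO2Me
Reagents that add atoms: methyl chloroformate, COC(=O)Cl
Why: Acylation of the lithium acetylide with a chloroformate is a standard alkynoate synthesis.

Step 2
Reactants: 2 methyl 4-(TBS-oxy)but-2-ynoate
Product: 3 methyl (Z)-4-(TBS-oxy)-3-methylbut-2-enoate
Conditions: Me2CuLi, THF, −78 °C; MeOH, −78 °C
Reagents that add atoms: lithium dimethylcuprate, [Li+].C[Cu-]C
Why: Syn carbocupration of the ynoate and cold protonation place methyl and hydrogen cis, so the ester and the silyloxymethyl group end cis.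

Step 3
Reactants: 3 methyl (Z)-4-(TBS-oxy)-3-methylbut-2-enoate
Product: 4 (Z)-4-(TBS-oxy)-3-methylbut-2-en-1-ol
Conditions: i-Bu2AlH, CH2Cl2, −78 °C
Reagents that add atoms: none
Why: 1,2-Reduction of the enoate by the aluminium hydride leaves the alkene geometry and the silyl ether untouched.

Step 4
Reactants: 4 (Z)-4-(TBS-oxy)-3-methylbut-2-en-1-ol
Product: 5 (Z)-4-(TBS-oxy)-3-methylbut-2-en-1-yl acetate
Conditions: Ac2O, pyridine, DMAP (cat.), CH2Cl2, 0 °C
Reagents that add atoms: acetic anhydride, CC(=O)OC(C)=O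
Why: DMAP-catalysed acetylation turns the hydroxyl into a leaving group for π-allyl formation.

Step 5
Reactants: 5 (Z)-4-(TBS-oxy)-3-methylbut-2-en-1-yl acetate
Product: 6 (Z)-γ,γ-disubstituted allylboronate, pinacol ester (CH2OTBS cis to CH2B)
Conditions: B2pin2, Pd(dba)2 (cat.), DMSO, 50 °C
Reagents that add atoms: bis(pinacolato)diboron, CC1(C)OB(OC1(C)C)B1OC(C)(C)C(C)(C)O1
Why: Miyaura-type allylic borylation puts boron on the unsubstituted terminus, and the alkene keeps its geometry because syn/anti exchange would need a tertiary σ-allyl palladium.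

Step 6
Reactants: 6 (Z)-allylboronate; 7 methyl 4-oxobutanoate
Product: 8 methyl (4S,5R)-4-hydroxy-5-methyl-5-(TBS-oxymethyl)hept-6-enoate (C3–OH, quaternary C4 with vinyl)
Conditions: (R)-TRIP phosphoric acid (5 mol %), 4 Å MS, toluene, 0 °C
Reagents that add atoms: none
Why: Chiral phosphoric acid-catalysed allylboration runs through a closed chair with the aldehyde chain and γ-methyl equatorial and the γ-CH2OTBS axial, so the (Z)-reagent sets the C3 hydroxyl anti to the C4 methyl while the catalyst selects the Re face, giving (3S,4R).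

Step 7
Reactants: 8 hydroxy ester
Product: 9 methyl (4S,5R)-4-(TBS-oxy)-5-methyl-5-(TBS-oxymethyl)hept-6-enoate
Conditions: TBSOTf, 2,6-lutidine, CH2Cl2, −78 → 0 °C
Reagents that add atoms: tert-butyldimethylsilyl triflate, CC(C)(C)[Si](C)(C)OS(=O)(=O)C(F)(F)F
Why: Silyl triflate silylation protects the hindered secondary alcohol under non-basic conditions before it can lactonise onto the ester.

Step 8
Reactants: 9 bis-silyl ester
Product: 10 (4S,5R)-N-methoxy-N,5-dimethyl-4-(TBS-oxy)-5-(TBS-oxymethyl)hept-6-enamide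
Conditions: MeNH(OMe)·HCl, i-PrMgCl, THF, −20 → 0 °C
Reagents that add atoms: N,O-dimethylhydroxylamine hydrochloride, CNOC.Cl
Why: Magnesium amide aminolysis converts the ester into the Weinreb amide needed for a single, clean acylation later.

Step 9
Reactants: 10 Weinreb amide
Product: 11 (4S,5R)-N-methoxy-N,5-dimethyl-6-oxo-4-(TBS-oxy)-5-(TBS-oxymethyl)hexanamide (C5 aldehyde)
Conditions: O3, CH2Cl2, −78 °C; PPh3
Reagents that add atoms: ozone, [O-][O+]=O
Why: Ozonolysis with reductive work-up cleaves the only alkene to a non-enolisable α-quaternary aldehyde.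

Step 10
Reactants: 11 aldehyde
Product: 12 (4S,5R,6E)-7-iodo-N-methoxy-N,5-dimethyl-4-(TBS-oxy)-5-(TBS-oxymethyl)hept-6-enamide
Conditions: CrCl2, CHI3, THF, 0 → 23 °C
Reagents that add atoms: iodoform, IC(I)I
Why: Takai olefination gives the (E)-vinyl iodide, the quaternary neighbour reinforcing the usual (E) preference.

Step 11
Reactants: 12 vinyl iodide; 13 (E)-prop-1-en-1-ylboronic acid
Product: 14 (4S,5R,6E,8E)-N-methoxy-N,5-dimethyl-4-(TBS-oxy)-5-(TBS-oxymethyl)deca-6,8-dienamide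
Conditions: Pd(PPh3)4 (cat.), K3PO4, THF/H2O, 50 °C
Reagents that add atoms: none
Why: Suzuki–Miyaura coupling joins the two sp2 carbons with retention at both alkenes, giving the (E,E)-diene C5–C8 with C17.

Step 12
Reactants: 14 diene Weinreb amide; 15 methyl 2-(benzyloxy)acetate
Product: 16 methyl (6S,7R,8E,10E)-2-(benzyloxy)-7-methyl-3-oxo-6-(TBS-oxy)-7-(TBS-oxymethyl)dodeca-8,10-dienoate (both C2 epimers)
Conditions: 15, LiN(i-Pr)2, THF, −78 °C; then 14, −78 → −20 °C; NH4Cl
Reagents that add atoms: none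
Why: Claisen-type acylation of the ester enolate by the Weinreb amide stops at the chelated tetrahedral adduct and releases the α-benzyloxy β-keto ester on work-up, the new C9 centre being erased in the next step.

Step 13
Reactants: 16 β-keto ester
Product: 17 methyl (2E,6S,7R,8E,10E)-2-(benzyloxy)-7-methyl-6-(TBS-oxy)-7-(TBS-oxymethyl)-3-(triflyloxy)dodeca-2,8,10-trienoate (triflate cis to ester)
Conditions: NaH, Et2O, 0 °C; Tf2O, −78 → 0 °C
Reagents that add atoms: trifluoromethanesulfonic anhydride, O=S(=O)(OS(=O)(=O)C(F)(F)F)C(F)(F)F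
Why: The sodium enolate is held in the six-membered chelate between enolate and ester oxygens, so O-triflation gives the isomer with triflate cis to the ester and the tether cis to the benzyloxy group.

Step 14
Reactants: 17 enol triflate
Product: 18 methyl (2Z,6S,7R,8E,10E)-2-(benzyloxy)-3,7-dimethyl-6-(TBS-oxy)-7-(TBS-oxymethyl)dodeca-2,8,10-trienoate
Conditions: Me2Zn, Pd(PPh3)4 (cat.), THF, 0 → 40 °C
Reagents that add atoms: dimethylzinc, C[Zn]C
Why: Negishi coupling replaces the triflate by methyl (C20) with retention, so the methyl is cis to the ester and the tetrasubstituted (2Z)-enol ether forms as one isomer.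

Step 15
Reactants: 18 triene ester
Product: 19 methyl 9α-(benzyloxy)-3β,18-bis(TBS-oxy)pentanorlabd-6-en-11-oate (trans-decalin; 5α-H, 8β-CH3, 10β-CH3)
Conditions: Me2AlCl (2 equiv), CH2Cl2, −20 → 40 °C
Reagents that add atoms: none
Why: Proposed new method: a tetrasubstituted, donor-substituted dienophile has not been shown to cyclise in this way, but the step should follow the concerted, suprafacial [4+2] path of the closest known class, the Lewis acid-promoted intramolecular Diels–Alder reaction of 1,7,9-decatrienes with a terminally activated (E)-dienophile, which gives trans-decalins. Bidentate binding of aluminium to the ester carbonyl and the benzyloxy oxygen ties up the donor lone pair and lowers the LUMO, which is why a chelating ether was chosen on C9. Ring B closes as the new cyclohexene (C5–C10 and C8–C9 formed, C6=C7 left behind) and ring A closes at the same time as the six-membered carbocycle spanned by the C1–C4 tether (fused mode). C9 and C10 follow from the (Z)-alkene (ester and methyl cis, both β; benzyloxy α), C5 from the ester-endo, tether-exo transition state that gives the trans fusion, and C8 from the (E)-propenyl terminus, whose methyl ends cis to the ester (8β). The absolute sense is relayed from C3 and C4 through a chair-like tether with the C3 silyloxy and C18 silyloxymethyl groups equatorial, so only one diene face is reached. The step needs endo and diene-face selectivity, the first secured by the chelated ester and the second by that chair.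

Step 16
Reactants: 19 Diels–Alder adduct
Product: 20 methyl 9α-(benzyloxy)-3β,18-bis(TBS-oxy)pentanorlabd-7-en-11-oate
Conditions: RuHCl(CO)(PPh3)3 (5 mol %), toluene, 90 °C
Reagents that add atoms: none
Why: Ruthenium hydride alkene isomerisation (hydrometalation and β-hydride elimination) moves C6=C7 to the trisubstituted C7=C8 position, driven by substitution and by relief of the C17/C20 diaxial contact, and erases the C8 centre on purpose.

Step 17
Reactants: 20 7-ene
Product: 21 methyl 9α-(benzyloxy)-3β,18-bis(TBS-oxy)pentanorlabdan-11-oate (8α-CH3)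
Conditions: Mn(dpm)3 (10 mol %), PhSiH3, t-BuOOH, i-PrOH, 23 °C
Reagents that add atoms: none
Why: Hydrogen-atom-transfer hydrogenation (Mukaiyama type) gives the tertiary C8 radical, which is quenched under product-like control so that C17 ends equatorial (8α) and not syn-diaxial to C20, the opposite of surface hydrogenation.

Step 18
Reactants: 21 saturated ester
Product: 22 9α-(benzyloxy)-3β,18-bis(TBS-oxy)pentanorlabdan-11-ol
Conditions: LiAlH4, THF, 0 → 40 °C
Reagents that add atoms: none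
Why: Hydride reduction of the hindered ester gives the neopentyl primary alcohol at C11.

Step 19
Reactants: 22 primary alcohol
Product: 23 9α-(benzyloxy)-3β,18-bis(TBS-oxy)pentanorlabdan-11-al
Conditions: Dess–Martin periodinane, NaHCO3, CH2Cl2, 23 °C
Reagents that add atoms: none
Why: Dess–Martin oxidation stops at the non-enolisable α-benzyloxy aldehyde.

Step 20
Reactants: 23 aldehyde
Product: 24 9α-(benzyloxy)-3β,18-bis(TBS-oxy)-13,14,15,16-tetranorlabd-11-ene
Conditions: Ph3PCH3Br, KOt-Bu, THF, 0 → 40 °C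
Reagents that add atoms: methyltriphenylphosphonium bromide, C[P+](c1ccccc1)(c1ccccc1)c1ccccc1.[Br-]
Why: Wittig methylenation installs C12 as a terminal alkene for the later hydroboration.

Step 21
Reactants: 24 vinyl compound
Product: 25 9α-(benzyloxy)-13,14,15,16-tetranorlabd-11-ene-3β,18-diol
Conditions: Bu4NF, THF, 23 → 50 °C
Reagents that add atoms: none
Why: Fluoride desilylation frees both hydroxyls while the benzyl ether and the alkene are untouched.

Step 22
Reactants: 25 diol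
Product: 26 9α-(benzyloxy)-13,14,15,16-tetranorlabd-11-ene-3β,18-diyl diacetate
Conditions: Ac2O, pyridine, DMAP (cat.), CH2Cl2, 23 °C
Reagents that add atoms: acetic anhydride, CC(=O)OC(C)=O
Why: Acetylation puts the two final acetates in place now, since every later step tolerates them.

Step 23
Reactants: 27 tert-butyl(but-3-yn-1-yloxy)dimethylsilane
Product: 28 5-(TBS-oxy)pent-2-yn-1-ol
Conditions: n-BuLi, THF, −78 °C; (CH2O)n, −78 → 23 °C; NH4Cl
Reagents that add atoms: paraformaldehyde (as formaldehyde), C=O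
Why: Hydroxymethylation of the lithium acetylide with formaldehyde gives the propargylic alcohol.

Step 24
Reactants: 28 propargylic alcohol
Product: 29 (Z)-3-iodo-5-(TBS-oxy)pent-2-en-1-ol
Conditions: NaAlH2(OCH2CH2OMe)2, THF, 0 → 23 °C; I2, −78 °C
Reagents that add atoms: iodine, II
Why: Hydroxyl-directed trans-hydroalumination and iodinolysis of the vinylalane give the (Z)-3-iodo allylic alcohol as one regio- and stereoisomer.

Step 25
Reactants: 26 vinyl diacetate; 29 (Z)-vinyl iodide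
Product: 31 (E)-9α-(benzyloxy)-16-(hydroxymethyl)-15-(TBS-oxy)labd-13(16)-ene-3β,18-diyl diacetate (C12 cis to the CH2OH on C16), via B-alkyl-9-BBN adduct 30 (not isolated)
Conditions: 9-BBN, THF, 23 → 40 °C; then 29, Pd(dppf)Cl2 (cat.), AsPh3, K3PO4, DMF/H2O, 23 °C
Reagents that add atoms: none
Why: Anti-Markovnikov hydroboration of the vinyl group and B-alkyl Suzuki–Miyaura coupling form C12–C13 with retention of the iodide geometry.

Step 26
Reactants: 31 allylic alcohol
Product: 32 (13R,16R)-13,16-epoxide of 31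
Conditions: Ti(Oi-Pr)4, D-(−)-diisopropyl tartrate, t-BuOOH, 4 Å MS, CH2Cl2, −20 °C
Reagents that add atoms: tert-butyl hydroperoxide, CC(C)(C)OO
Why: Sharpless asymmetric epoxidation of the 3,3-disubstituted allylic alcohol is reagent-controlled, the D-tartrate delivering oxygen to the face that gives the (13R,16R)-epoxide.

Step 27
Reactants: 32 epoxy alcohol
Product: 34 (13S,16R)-9α,13-epoxy-16-(hydroxymethyl)-15-(TBS-oxy)labdane-3β,16,18-triol 3,18-diacetate, via debenzylated epoxy alcohol 33 (not isolated)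
Conditions: H2 (1 atm), Pd(OH)2/C, EtOAc, 23 °C; then CSA (10 mol %), CH2Cl2, 0 °C
Reagents that add atoms: none
Why: Hydrogenolysis frees the C9 hydroxyl, which opens the protonated epoxide by 5-exo attack at tertiary C13 with inversion, so the epoxide configuration becomes the (13S) spiro ether.

Step 28
Reactants: 34 spiro ether diol
Product: 36 (13S)-9α,13-epoxy-15-(TBS-oxy)labdane-3β,16,18-triol 3,18-diacetate, via C16 aldehyde 35 (not isolated)
Conditions: NaIO4, THF/H2O, 0 °C; then NaBH4, MeOH, 0 °C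
Reagents that add atoms: none
Why: Periodate glycol cleavage removes the extra carbon as formaldehyde and borohydride reduces the non-epimerisable aldehyde to the C16 alcohol.

Step 29
Reactants: 36 silyl ether
Product: 37 (13S)-9α,13-epoxylabdane-3β,15,16,18-tetrol 3,18-diacetate
Conditions: HF·pyridine, pyridine/THF, 0 → 23 °C
Reagents that add atoms: none
Why: Buffered fluoride desilylation removes the primary silyl ether without acetate migration.

Step 30
Reactants: 37 diol
Product: 38 (13S)-3β,18-diacetoxy-9α,13-epoxylabdan-15,16-olide (C15 carbonyl, C16–O), the target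
Conditions: TEMPO (20 mol %), PhI(OAc)2, CH2Cl2, 23 °C
Reagents that add atoms: none
Why: TEMPO oxidation attacks the unhindered C15 alcohol first, the neopentyl C16 hydroxyl traps the aldehyde as a lactol and this is oxidised to the γ-lactone, C13 staying untouched because no base is present.

## Compound list

1 | tert-butyldimethyl(prop-2-yn-1-yloxy)silane | C#CCO[Si](C)(C)C(C)(C)C | starting material
2 | methyl 4-(TBS-oxy)but-2-ynoate | COC(=O)C#CCO[Si](C)(C)C(C)(C)C | intermediate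
3 | methyl (Z)-4-(TBS-oxy)-3-methylbut-2-enoate | COC(=O)/C=C(/C)CO[Si](C)(C)C(C)(C)C | intermediate
4 | (Z)-4-(TBS-oxy)-3-methylbut-2-en-1-ol | OC/C=C(/C)CO[Si](C)(C)C(C)(C)C | intermediate
5 | (Z)-4-(TBS-oxy)-3-methylbut-2-en-1-yl acetate | CC(=O)OC/C=C(/C)CO[Si](C)(C)C(C)(C)C | intermediate
6 | (Z)-tert-butyldimethyl{[2-methyl-4-(pinacolboryl)but-2-en-1-yl]oxy}silane | CC1(C)OB(C/C=C(/C)CO[Si](C)(C)C(C)(C)C)OC1(C)C | intermediate
7 | methyl 4-oxobutanoate | COC(=O)CCC=O | starting material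
8 | methyl (4S,5R)-4-hydroxy-5-methyl-5-(TBS-oxymethyl)hept-6-enoate | CC(C)(C)[Si](C)(C)OC[C@](C=C)(C)[C@@H](O)CCC(=O)OC | intermediate
9 | methyl (4S,5R)-4-(TBS-oxy)-5-methyl-5-(TBS-oxymethyl)hept-6-enoate | CC(C)(C)[Si](C)(C)OC[C@](C=C)(C)[C@@H](O[Si](C)(C)C(C)(C)C)CCC(=O)OC | intermediate
10 | (4S,5R)-N-methoxy-N,5-dimethyl-4-(TBS-oxy)-5-(TBS-oxymethyl)hept-6-enamide | CC(C)(C)[Si](C)(C)OC[C@](C=C)(C)[C@@H](O[Si](C)(C)C(C)(C)C)CCC(=O)N(C)OC | intermediate
11 | (4S,5R)-N-methoxy-N,5-dimethyl-6-oxo-4-(TBS-oxy)-5-(TBS-oxymethyl)hexanamide | CC(C)(C)[Si](C)(C)OC[C@](C=O)(C)[C@@H](O[Si](C)(C)C(C)(C)C)CCC(=O)N(C)OC | intermediate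
12 | (4S,5R,6E)-7-iodo-N-methoxy-N,5-dimethyl-4-(TBS-oxy)-5-(TBS-oxymethyl)hept-6-enamide | CC(C)(C)[Si](C)(C)OC[C@](/C=C/I)(C)[C@@H](O[Si](C)(C)C(C)(C)C)CCC(=O)N(C)OC | intermediate
13 | (E)-prop-1-en-1-ylboronic acid | C/C=C/B(O)O | starting material
14 | (4S,5R,6E,8E)-N-methoxy-N,5-dimethyl-4-(TBS-oxy)-5-(TBS-oxymethyl)deca-6,8-dienamide | CC(C)(C)[Si](C)(C)OC[C@](/C=C/C=C/C)(C)[C@@H](O[Si](C)(C)C(C)(C)C)CCC(=O)N(C)OC | intermediate
15 | methyl 2-(benzyloxy)acetate | COC(=O)COCc1ccccc1 | starting material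
16 | methyl (6S,7R,8E,10E)-2-(benzyloxy)-7-methyl-3-oxo-6-(TBS-oxy)-7-(TBS-oxymethyl)dodeca-8,10-dienoate (C2 epimers) | CC(C)(C)[Si](C)(C)OC[C@](/C=C/C=C/C)(C)[C@@H](O[Si](C)(C)C(C)(C)C)CCC(=O)C(OCc1ccccc1)C(=O)OC | intermediate
17 | methyl (2E,6S,7R,8E,10E)-2-(benzyloxy)-7-methyl-6-(TBS-oxy)-7-(TBS-oxymethyl)-3-(triflyloxy)dodeca-2,8,10-trienoate | CC(C)(C)[Si](C)(C)OC[C@](/C=C/C=C/C)(C)[C@@H](O[Si](C)(C)C(C)(C)C)CC/C(OS(=O)(=O)C(F)(F)F)=C(\OCc1ccccc1)C(=O)OC | intermediate
18 | methyl (2Z,6S,7R,8E,10E)-2-(benzyloxy)-3,7-dimethyl-6-(TBS-oxy)-7-(TBS-oxymethyl)dodeca-2,8,10-trienoate | CC(C)(C)[Si](C)(C)OC[C@](/C=C/C=C/C)(C)[C@@H](O[Si](C)(C)C(C)(C)C)CC/C(C)=C(\OCc1ccccc1)C(=O)OC | intermediate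
19 | methyl 9α-(benzyloxy)-3β,18-bis(TBS-oxy)pentanorlabd-6-en-11-oate (5α-H, 8β-CH3, 10β-CH3) | CC(C)(C)[Si](C)(C)OC[C@]1(C)[C@@H](O[Si](C)(C)C(C)(C)C)CC[C@@]2(C)[C@H]1C=C[C@H](C)[C@]2(OCc3ccccc3)C(=O)OC | intermediate
20 | methyl 9α-(benzyloxy)-3β,18-bis(TBS-oxy)pentanorlabd-7-en-11-oate | CC(C)(C)[Si](C)(C)OC[C@]1(C)[C@@H](O[Si](C)(C)C(C)(C)C)CC[C@@]2(C)[C@H]1CC=C(C)[C@]2(OCc3ccccc3)C(=O)OC | intermediate
21 | methyl 9α-(benzyloxy)-3β,18-bis(TBS-oxy)pentanorlabdan-11-oate (8α-CH3) | CC(C)(C)[Si](C)(C)OC[C@]1(C)[C@@H](O[Si](C)(C)C(C)(C)C)CC[C@@]2(C)[C@H]1CC[C@@H](C)[C@]2(OCc3ccccc3)C(=O)OC | intermediate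
22 | 9α-(benzyloxy)-3β,18-bis(TBS-oxy)pentanorlabdan-11-ol | CC(C)(C)[Si](C)(C)OC[C@]1(C)[C@@H](O[Si](C)(C)C(C)(C)C)CC[C@@]2(C)[C@H]1CC[C@@H](C)[C@]2(OCc3ccccc3)CO | intermediate
23 | 9α-(benzyloxy)-3β,18-bis(TBS-oxy)pentanorlabdan-11-al | CC(C)(C)[Si](C)(C)OC[C@]1(C)[C@@H](O[Si](C)(C)C(C)(C)C)CC[C@@]2(C)[C@H]1CC[C@@H](C)[C@]2(OCc3ccccc3)C=O | intermediate
24 | 9α-(benzyloxy)-3β,18-bis(TBS-oxy)-13,14,15,16-tetranorlabd-11-ene | CC(C)(C)[Si](C)(C)OC[C@]1(C)[C@@H](O[Si](C)(C)C(C)(C)C)CC[C@@]2(C)[C@H]1CC[C@@H](C)[C@]2(OCc3ccccc3)C=C | intermediate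
25 | 9α-(benzyloxy)-13,14,15,16-tetranorlabd-11-ene-3β,18-diol | OC[C@]1(C)[C@@H](O)CC[C@@]2(C)[C@H]1CC[C@@H](C)[C@]2(OCc3ccccc3)C=C | intermediate
26 | 9α-(benzyloxy)-13,14,15,16-tetranorlabd-11-ene-3β,18-diyl diacetate | CC(=O)OC[C@]1(C)[C@@H](OC(C)=O)CC[C@@]2(C)[C@H]1CC[C@@H](C)[C@]2(OCc3ccccc3)C=C | intermediate
27 | tert-butyl(but-3-yn-1-yloxy)dimethylsilane | C#CCCO[Si](C)(C)C(C)(C)C | starting material
28 | 5-(TBS-oxy)pent-2-yn-1-ol | OCC#CCCO[Si](C)(C)C(C)(C)C | intermediate
29 | (Z)-3-iodo-5-(TBS-oxy)pent-2-en-1-ol | OC/C=C(\I)CCO[Si](C)(C)C(C)(C)C | intermediate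
30 | B-alkyl-9-BBN adduct of 26 (boron on C12) | CC(=O)OC[C@]1(C)[C@@H](OC(C)=O)CC[C@@]2(C)[C@H]1CC[C@@H](C)[C@]2(OCc3ccccc3)CCB4C5CCCC4CCC5 | intermediate (not isolated)
31 | (E)-9α-(benzyloxy)-16-(hydroxymethyl)-15-(TBS-oxy)labd-13(16)-ene-3β,18-diyl diacetate | CC(=O)OC[C@]1(C)[C@@H](OC(C)=O)CC[C@@]2(C)[C@H]1CC[C@@H](C)[C@]2(OCc3ccccc3)CC/C(CCO[Si](C)(C)C(C)(C)C)=C\CO | intermediate
32 | (13R,16R)-9α-(benzyloxy)-13,16-epoxy-16-(hydroxymethyl)-15-(TBS-oxy)labdane-3β,18-diyl diacetate | CC(=O)OC[C@]1(C)[C@@H](OC(C)=O)CC[C@@]2(C)[C@H]1CC[C@@H](C)[C@]2(OCc3ccccc3)CC[C@]4(CCO[Si](C)(C)C(C)(C)C)O[C@@H]4CO | intermediate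
33 | (13R,16R)-13,16-epoxy-9α-hydroxy-16-(hydroxymethyl)-15-(TBS-oxy)labdane-3β,18-diyl diacetate | CC(=O)OC[C@]1(C)[C@@H](OC(C)=O)CC[C@@]2(C)[C@H]1CC[C@@H](C)[C@]2(O)CC[C@]4(CCO[Si](C)(C)C(C)(C)C)O[C@@H]4CO | intermediate (not isolated)
34 | (13S,16R)-9α,13-epoxy-16-(hydroxymethyl)-15-(TBS-oxy)labdane-3β,16,18-triol 3,18-diacetate | CC(=O)OC[C@]1(C)[C@@H](OC(C)=O)CC[C@@]2(C)[C@H]1CC[C@@H](C)[C@]21CC[C@](CCO[Si](C)(C)C(C)(C)C)([C@H](O)CO)O1 | intermediate
35 | (13S)-3β,18-diacetoxy-9α,13-epoxy-15-(TBS-oxy)labdan-16-al | CC(=O)OC[C@]1(C)[C@@H](OC(C)=O)CC[C@@]2(C)[C@H]1CC[C@@H](C)[C@]21CC[C@](CCO[Si](C)(C)C(C)(C)C)(C=O)O1 | intermediate (not isolated)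
36 | (13S)-9α,13-epoxy-15-(TBS-oxy)labdane-3β,16,18-triol 3,18-diacetate | CC(=O)OC[C@]1(C)[C@@H](OC(C)=O)CC[C@@]2(C)[C@H]1CC[C@@H](C)[C@]21CC[C@](CCO[Si](C)(C)C(C)(C)C)(CO)O1 | intermediate
37 | (13S)-9α,13-epoxylabdane-3β,15,16,18-tetrol 3,18-diacetate | CC(=O)OC[C@]1(C)[C@@H](OC(C)=O)CC[C@@]2(C)[C@H]1CC[C@@H](C)[C@]21CC[C@](CCO)(CO)O1 | intermediate
38 | (13S)-3β,18-diacetoxy-9α,13-epoxylabdan-15,16-olide | CC(=O)OC[C@]1(C)[C@@H](OC(C)=O)CC[C@@]2(C)[C@H]1CC[C@@H](C)[C@]21CC[C@]2(COC(=O)C2)O1 | target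

## Summary and risks

Total step count: 30. Longest linear sequence: 28 steps (steps 1–22 and 25–30).

**Step 15 (Proposed new method).** The hindered, donor-substituted alkene may fail to reach the transition state before the Lewis acid ionises the benzyl enol ether or degrades the diene, or the cycloaddition may run through exo or cis-fused pathways. The fallback uses known chemistry, sets out from 14 and returns at 21.
- Methylmagnesium bromide converts the Weinreb amide into the methyl ketone F1.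
- Horner–Wadsworth–Emmons reaction with trimethyl phosphonoacetate gives the (E)-3-methyl enoate F2, the minor (Z)-isomer being removed.
- This terminally activated (E)-trienoate belongs to the established class; Et2AlCl-promoted cyclisation should give the trans-decalin ester F3 (9α-H).
- RuHCl(CO)(PPh3)3 moves the alkene to give the 7-ene F4, and Mn(dpm)3/PhSiH3/t-BuOOH hydrogenation gives the 8α-methyl ester F5.
- Enolisation with KN(SiMe3)2 and oxidation with 2-(phenylsulfonyl)-3-phenyloxaziridine introduce oxygen from the α face, anti to C20, giving the 9α-hydroxy ester F6.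
- Benzylation with 2-benzyloxy-1-methylpyridinium triflate and MgO in PhCF3 at 85 °C gives 21.

**Step 16.** The ruthenium hydride may also walk the alkene toward C5, which would scramble the ring fusion on return, or the migration may stall. The fallback corrects C8 without any alkene transposition, sets out from 19 and returns at 21.
- Hydrogenation over Pd/C saturates C6=C7 and cleaves the benzyl ether, giving the 8β-methyl hydroxy ester F7.
- Photochemical hydrogen-atom-transfer epimerisation of the strained tertiary C8–H centre ((Bu4N)4W10O32, bis(2,4,6-triisopropylphenyl) disulfide, 390 nm, MeCN) relaxes the axial methyl to the equatorial 8α-methyl hydroxy ester F8.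
- Benzylation as above gives 21.

**Step 13.** Enolate geometry may be eroded, for example through a competing five-membered chelate involving the benzyloxy oxygen, so that triflation gives a mixture of alkene isomers. The fallback abandons enolate chemistry for olefination, sets out from 14 and returns at 18.
- Methylmagnesium bromide gives the methyl ketone F9 (identical with F1).
- Horner–Wadsworth–Emmons reaction with methyl 2-(benzyloxy)-2-(dimethoxyphosphoryl)acetate and LiN(SiMe3)2 gives 18 together with its (2E)-isomer F10.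
- The isomers are separated on silica (silver nitrate-doped if needed) and only 18 is carried on.

## Further compounds

F1 | step 15 | (5S,6R,7E,9E)-6-methyl-5-(TBS-oxy)-6-(TBS-oxymethyl)undeca-7,9-dien-2-one | CC(C)(C)[Si](C)(C)OC[C@](/C=C/C=C/C)(C)[C@@H](O[Si](C)(C)C(C)(C)C)CCC(C)=O
F2 | step 15 | methyl (2E,6S,7R,8E,10E)-3,7-dimethyl-6-(TBS-oxy)-7-(TBS-oxymethyl)dodeca-2,8,10-trienoate | CC(C)(C)[Si](C)(C)OC[C@](/C=C/C=C/C)(C)[C@@H](O[Si](C)(C)C(C)(C)C)CC/C(C)=C/C(=O)OC
F3 | step 15 | methyl 3β,18-bis(TBS-oxy)pentanorlabd-6-en-11-oate (9α-H, 8β-CH3) | CC(C)(C)[Si](C)(C)OC[C@]1(C)[C@@H](O[Si](C)(C)C(C)(C)C)CC[C@@]2(C)[C@H]1C=C[C@H](C)[C@@H]2C(=O)OC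
F4 | step 15 | methyl 3β,18-bis(TBS-oxy)pentanorlabd-7-en-11-oate (9α-H) | CC(C)(C)[Si](C)(C)OC[C@]1(C)[C@@H](O[Si](C)(C)C(C)(C)C)CC[C@@]2(C)[C@H]1CC=C(C)[C@@H]2C(=O)OC
F5 | step 15 | methyl 3β,18-bis(TBS-oxy)pentanorlabdan-11-oate (9α-H, 8α-CH3) | CC(C)(C)[Si](C)(C)OC[C@]1(C)[C@@H](O[Si](C)(C)C(C)(C)C)CC[C@@]2(C)[C@H]1CC[C@@H](C)[C@@H]2C(=O)OC
F6 | step 15 | methyl 9α-hydroxy-3β,18-bis(TBS-oxy)pentanorlabdan-11-oate (8α-CH3) | CC(C)(C)[Si](C)(C)OC[C@]1(C)[C@@H](O[Si](C)(C)C(C)(C)C)CC[C@@]2(C)[C@H]1CC[C@@H](C)[C@]2(O)C(=O)OC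
F7 | step 16 | methyl 9α-hydroxy-3β,18-bis(TBS-oxy)pentanorlabdan-11-oate (8β-CH3) | CC(C)(C)[Si](C)(C)OC[C@]1(C)[C@@H](O[Si](C)(C)C(C)(C)C)CC[C@@]2(C)[C@H]1CC[C@H](C)[C@]2(O)C(=O)OC
F8 | step 16 | methyl 9α-hydroxy-3β,18-bis(TBS-oxy)pentanorlabdan-11-oate (8α-CH3) | CC(C)(C)[Si](C)(C)OC[C@]1(C)[C@@H](O[Si](C)(C)C(C)(C)C)CC[C@@]2(C)[C@H]1CC[C@@H](C)[C@]2(O)C(=O)OC
F9 | step 13 | (5S,6R,7E,9E)-6-methyl-5-(TBS-oxy)-6-(TBS-oxymethyl)undeca-7,9-dien-2-one | CC(C)(C)[Si](C)(C)OC[C@](/C=C/C=C/C)(C)[C@@H](O[Si](C)(C)C(C)(C)C)CCC(C)=O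
F10 | step 13 | methyl (2E,6S,7R,8E,10E)-2-(benzyloxy)-3,7-dimethyl-6-(TBS-oxy)-7-(TBS-oxymethyl)dodeca-2,8,10-trienoate | CC(C)(C)[Si](C)(C)OC[C@](/C=C/C=C/C)(C)[C@@H](O[Si](C)(C)C(C)(C)C)CC/C(C)=C(/OCc1ccccc1)C(=O)OC
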